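**Retrosynthetic overview**
1. The furan ring is closed last, by a Nenitzescu-type annulation of a 2-(pyrrolidin-1-yl)pyranochromone (nucleophilic C3, amine leaving group on C2) with 2,2-dimethyl-2H-chromene-5,8-dione; the second quinone oxygen becomes the free B-ring phenol.
2. The quinone comes from 5,8-dimethoxy-2,2-dimethylchroman-4-one (reduction/dehydration, then CAN). The chromanone is made in the key step from an o-fluoroacetophenone and acetone: enolate aldol addition (C3–C2) followed by intramolecular SNAr of the aldolate oxygen (O1–C8a), a formal [4+2] in which acetone serves as a C–O two-atom unit.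
3. Enabling feature: in the B-ring chromene, C4 is bonded to C4a, which is ortho to the oxygen-bearing C8a. A temporary C4 ketone therefore turns C3 into an enolate carbon and makes an ortho C8a–F bond SNAr-active; the para-dioxygenated benzene ring (C5/C8) is a masked quinone.
4. Ring-A half: phloroacetophenone → propargyl-ether Claisen (A-ring pyran, unambiguous by symmetry) → allyl ether (marks the future 5-OH) → γ-pyrone via ketene dithioacetal and pyrrolidine → Claisen to C6 → cross-metathesis to prenyl.
5. Ring order: B-ring pyranone (key step) → A-ring pyran → γ-pyrone → furan.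

Key step: step 2

Remark on the chemistry: the target has no stereogenic centre or axis (its only stereo-elements are ring-enforced cis alkenes), so no stereocontrol is needed; the one sp3 carbinol centre that appears on the way is racemic and is destroyed in the same step.

**Route**

Step 1
Reactants: 1 2-fluoro-1,4-dimethoxybenzene
Product: 3 1-(2-fluoro-3,6-dimethoxyphenyl)ethan-1-one, via aryllithium 2 (not isolated)
Conditions: n-BuLi, THF, −78 °C; N-methoxy-N-methylacetamide, −78 → 0 °C; 1 M HCl
Reagents that add atoms: N-methoxy-N-methylacetamide, CC(=O)N(C)OC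
Why: Directed ortho-metalation should occur at the C–H flanked by fluorine and methoxy (the most acidic, doubly coordinated site), and the Weinreb amide acylates the aryllithium once through its stable chelated tetrahedral adduct; the temperature is held at −78 °C so that the o-fluoroaryllithium does not lose LiF.

Step 2
Reactants: 3 1-(2-fluoro-3,6-dimethoxyphenyl)ethan-1-one; 4 acetone
Product: 7 5,8-dimethoxy-2,2-dimethyl-2,3-dihydro-4H-chromen-4-one, via lithium enolate 5 (not isolated), via lithium aldolate 6 (not isolated)
Conditions: LDA, THF, −78 °C; acetone (3 equiv), −78 °C; DMPU, −78 → 45 °C; aq. NH4Cl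
Reagents that add atoms: none
Why: LDA deprotonates the acetyl CH3, the only enolisable position, and the lithium enolate adds to acetone to give the tertiary lithium alkoxide 6 (C3–C2 bond); on warming with DMPU this alkoxide attacks the ortho C–F carbon by addition–elimination through a Meisenheimer adduct stabilised by the ortho aryl-ketone carbonyl, and loss of LiF closes the pyranone (O1–C8a bond), the irreversible substitution draining the reversible aldol equilibrium. The closest known reaction types are the aldol addition of methyl-ketone lithium enolates to acetone and SNAr-terminated domino annulations of o-fluoroaryl carbonyl compounds, including the cyclisation of o-fluoroaryl β-hydroxy ketones to chroman-4-ones; the sequence is the polarity-reversed counterpart of the Kabbe chromanone synthesis. The ring closes in a 6-exo-trig mode at the aromatic carbon, through a six-membered transition state that holds the ketone coplanar with the arene. No stereocentre is formed. The step needs O-arylation at C–F and not at the other ortho position, which is secured because that position carries methoxy, a far poorer nucleofuge than fluoride; aryne formation is excluded because the fluorine has no ortho hydrogen.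

Step 3
Reactants: 7 5,8-dimethoxy-2,2-dimethyl-2,3-dihydro-4H-chromen-4-one
Product: 9 5,8-dimethoxy-2,2-dimethyl-2H-chromene, via chroman-4-ol 8 (not isolated)
Conditions: NaBH4, MeOH–THF, 0 → 25 °C; then 2 M HCl, 25 °C
Reagents that add atoms: none
Why: Borohydride reduction of the aryl ketone to the racemic benzylic alcohol, then acid-catalysed E1 dehydration through a benzylic cation stabilised by the ortho ring oxygen and ortho methoxy group (the standard chromanone-to-2,2-dimethylchromene conversion), should remove the temporary carbonyl and the transient stereocentre.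

Step 4
Reactants: 9 5,8-dimethoxy-2,2-dimethyl-2H-chromene
Product: 10 2,2-dimethyl-2H-chromene-5,8-dione
Conditions: CAN (2.5 equiv), MeCN–H2O, 0 °C, short reaction time
Reagents that add atoms: water, O
Why: CAN oxidative demethylation of a p-dimethoxyarene to the p-quinone (arene radical cation, ipso attack of water, loss of methanol) is a reaction type that tolerates a conjugated alkene, as in vinylquinone preparations, when run cold and briefly.

Step 5
Reactants: 11 1-(2,4,6-trihydroxyphenyl)ethan-1-one (phloroacetophenone)
Product: 13 1-(5,7-dihydroxy-2,2-dimethyl-2H-chromen-6-yl)ethan-1-one, via propargyl ether 12 (not isolated)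
Conditions: 3-chloro-3-methylbut-1-yne (1.1 equiv), K2CO3, KI, CuI (cat.), DMF, 65 °C; then 130 °C
Reagents that add atoms: 3-chloro-3-methylbut-1-yne, CC(C)(Cl)C#C
Why: Copper-assisted O-alkylation of the most acidic, non-chelated 4-OH, then aromatic propargyl Claisen rearrangement, 1,5-H shift and oxa-6π electrocyclisation, should give the 2,2-dimethylchromene as a single isomer because the two ortho positions of the ether are equivalent by symmetry.

Step 6
Reactants: 13 1-(5,7-dihydroxy-2,2-dimethyl-2H-chromen-6-yl)ethan-1-one
Product: 14 1-[5-hydroxy-2,2-dimethyl-7-(prop-2-en-1-yloxy)-2H-chromen-6-yl]ethan-1-one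
Conditions: allyl bromide (1.05 equiv), K2CO3 (1.1 equiv), acetone, 56 °C
Reagents that add atoms: allyl bromide, C=CCBr
Why: Williamson O-allylation should take the 7-OH, because the 5-OH is held in the stronger hydrogen bond to the acetyl carbonyl and is shielded by the peri C4–H.

Step 7
Reactants: 14 1-[5-hydroxy-2,2-dimethyl-7-(prop-2-en-1-yloxy)-2H-chromen-6-yl]ethan-1-one
Product: 15 1-[5-hydroxy-2,2-dimethyl-7-(prop-2-en-1-yloxy)-2H-chromen-6-yl]-3,3-bis(methylsulfanyl)prop-2-en-1-one
Conditions: t-BuOK (3.1 equiv), CS2 (1.2 equiv), THF, 0 °C; then MeI (2.05 equiv), 0 → 25 °C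
Reagents that add atoms: carbon disulfide, S=C=S; iodomethane, CI
Why: α-Oxoketene dithioacetal synthesis (enolate addition to CS2, double S-methylation of the ene-dithiolate, the chelated phenoxide being the poorer nucleophile) installs the future pyrone C2 at the carboxyl oxidation level.

Step 8
Reactants: 15 1-[5-hydroxy-2,2-dimethyl-7-(prop-2-en-1-yloxy)-2H-chromen-6-yl]-3,3-bis(methylsulfanyl)prop-2-en-1-one
Product: 17 8,8-dimethyl-5-(prop-2-en-1-yloxy)-2-(pyrrolidin-1-yl)-4H,8H-pyrano[2,3-f]chromen-4-one, via N,S-ketene acetal 16 (not isolated)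
Conditions: pyrrolidine (2.5 equiv), EtOH, 78 °C; then AcOH (5 equiv), 78 °C
Reagents that add atoms: pyrrolidine, C1CCNC1
Why: Addition–elimination of the amine on the push–pull ketene dithioacetal gives the N,S-acetal, and acid-promoted intramolecular addition–elimination by the only free phenol expels the second methanethiol to close the 2-aminochromone; the angular pyrone regiochemistry is fixed because the other ortho oxygen is allylated.

Step 9
Reactants: 17 8,8-dimethyl-5-(prop-2-en-1-yloxy)-2-(pyrrolidin-1-yl)-4H,8H-pyrano[2,3-f]chromen-4-one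
Product: 18 5-hydroxy-8,8-dimethyl-6-(prop-2-en-1-yl)-2-(pyrrolidin-1-yl)-4H,8H-pyrano[2,3-f]chromen-4-one
Conditions: N,N-diethylaniline, 195 °C, sealed tube, Ar
Reagents that add atoms: none
Why: Aromatic Claisen rearrangement: the [3,3] shift can reach only C6, the single free ortho position of the 5-allyloxy group, and tautomerisation should give the chelated 5-OH.

Step 10
Reactants: 18 5-hydroxy-8,8-dimethyl-6-(prop-2-en-1-yl)-2-(pyrrolidin-1-yl)-4H,8H-pyrano[2,3-f]chromen-4-one
Product: 19 5-hydroxy-8,8-dimethyl-6-(3-methylbut-2-en-1-yl)-2-(pyrrolidin-1-yl)-4H,8H-pyrano[2,3-f]chromen-4-one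
Conditions: Grubbs II catalyst (5 mol%), 2-methylbut-2-ene (30 equiv), CH2Cl2, 40 °C
Reagents that add atoms: 2-methylbut-2-ene, CC=C(C)C
Why: Olefin cross-metathesis of the terminal allyl alkene with 2-methylbut-2-ene should convert allyl into prenyl with loss of propene, the ring cis-alkene next to a quaternary carbon and the push–pull enaminone alkene being metathesis-inert.

Step 11
Reactants: 19 5-hydroxy-8,8-dimethyl-6-(3-methylbut-2-en-1-yl)-2-(pyrrolidin-1-yl)-4H,8H-pyrano[2,3-f]chromen-4-one; 10 2,2-dimethyl-2H-chromene-5,8-dione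
Product: 21 CNP0323631.0 (target), via hydroquinone adduct 20 (not isolated)
Conditions: AcOH, slow addition of 10 (1.05 equiv), 25 °C, then 60 °C, N2
Reagents that add atoms: none
Why: Nenitzescu-type benzofuran annulation (tertiary enaminone plus 1,4-benzoquinone): C3 of the 2-aminochromone should add to quinone C6, the position β to the C8 carbonyl that the pyran oxygen does not deactivate (the C5 carbonyl is a vinylogous ester); the adduct aromatises to hydroquinone 20, whose C5–OH, now ortho to the new bond, adds to the protonated C2 and expels pyrrolidinium to close the furan and leave the C8–OH as the free phenol, while acetic acid keeps the released amine protonated and away from the quinone.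

**Compound list**
1 | 2-fluoro-1,4-dimethoxybenzene | COc1ccc(OC)c(F)c1 | starting material
2 | (2-fluoro-3,6-dimethoxyphenyl)lithium | [Li]c1c(OC)ccc(OC)c1F | intermediate
3 | 1-(2-fluoro-3,6-dimethoxyphenyl)ethan-1-one | CC(=O)c1c(OC)ccc(OC)c1F | intermediate
4 | acetone | CC(C)=O | starting material
5 | lithium 1-(2-fluoro-3,6-dimethoxyphenyl)ethen-1-olate | [Li+].[O-]C(=C)c1c(OC)ccc(OC)c1F | intermediate
6 | lithium 4-(2-fluoro-3,6-dimethoxyphenyl)-2-methyl-4-oxobutan-2-olate | [Li+].[O-]C(C)(C)CC(=O)c1c(OC)ccc(OC)c1F | intermediate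
7 | 5,8-dimethoxy-2,2-dimethyl-2,3-dihydro-4H-chromen-4-one | COc1ccc(OC)c2c1OC(C)(C)CC2=O | intermediate
8 | 5,8-dimethoxy-2,2-dimethylchroman-4-ol (racemic) | COc1ccc(OC)c2c1OC(C)(C)CC2O | intermediate
9 | 5,8-dimethoxy-2,2-dimethyl-2H-chromene | COc1ccc(OC)c2c1OC(C)(C)C=C2 | intermediate
10 | 2,2-dimethyl-2H-chromene-5,8-dione | O=C1C=CC(=O)C2=C1OC(C)(C)C=C2 | intermediate
11 | 1-(2,4,6-trihydroxyphenyl)ethan-1-one | CC(=O)c1c(O)cc(O)cc1O | starting material
12 | 1-{2,6-dihydroxy-4-[(2-methylbut-3-yn-2-yl)oxy]phenyl}ethan-1-one | CC(=O)c1c(O)cc(OC(C)(C)C#C)cc1O | intermediate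
13 | 1-(5,7-dihydroxy-2,2-dimethyl-2H-chromen-6-yl)ethan-1-one | CC(=O)c1c(O)cc2OC(C)(C)C=Cc2c1O | intermediate
14 | 1-[5-hydroxy-2,2-dimethyl-7-(prop-2-en-1-yloxy)-2H-chromen-6-yl]ethan-1-one | CC(=O)c1c(OCC=C)cc2OC(C)(C)C=Cc2c1O | intermediate
15 | 1-[5-hydroxy-2,2-dimethyl-7-(prop-2-en-1-yloxy)-2H-chromen-6-yl]-3,3-bis(methylsulfanyl)prop-2-en-1-one | CSC(SC)=CC(=O)c1c(OCC=C)cc2OC(C)(C)C=Cc2c1O | intermediate
16 | 1-[5-hydroxy-2,2-dimethyl-7-(prop-2-en-1-yloxy)-2H-chromen-6-yl]-3-(methylsulfanyl)-3-(pyrrolidin-1-yl)prop-2-en-1-one | CSC(=CC(=O)c1c(OCC=C)cc2OC(C)(C)C=Cc2c1O)N1CCCC1 | intermediate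
17 | 8,8-dimethyl-5-(prop-2-en-1-yloxy)-2-(pyrrolidin-1-yl)-4H,8H-pyrano[2,3-f]chromen-4-one | O=c1cc(N2CCCC2)oc2c1c(OCC=C)cc1OC(C)(C)C=Cc21 | intermediate
18 | 5-hydroxy-8,8-dimethyl-6-(prop-2-en-1-yl)-2-(pyrrolidin-1-yl)-4H,8H-pyrano[2,3-f]chromen-4-one | O=c1cc(N2CCCC2)oc2c1c(O)c(CC=C)c1OC(C)(C)C=Cc21 | intermediate
19 | 5-hydroxy-8,8-dimethyl-6-(3-methylbut-2-en-1-yl)-2-(pyrrolidin-1-yl)-4H,8H-pyrano[2,3-f]chromen-4-one | O=c1cc(N2CCCC2)oc2c1c(O)c(CC=C(C)C)c1OC(C)(C)C=Cc21 | intermediate
20 | 3-(5,8-dihydroxy-2,2-dimethyl-2H-chromen-6-yl)-5-hydroxy-8,8-dimethyl-6-(3-methylbut-2-en-1-yl)-2-(pyrrolidin-1-yl)-4H,8H-pyrano[2,3-f]chromen-4-one | O=c1c(-c2cc(O)c3OC(C)(C)C=Cc3c2O)c(N2CCCC2)oc2c1c(O)c(CC=C(C)C)c1OC(C)(C)C=Cc21 | intermediate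
21 | CNP0323631.0: 5-hydroxy-6-prenyl coumaronochromone (benzofuro[2,3-b]chromen-4-one core) with a 2,2-dimethyl-2H-pyran fused at C7–O/C8 of ring A and a second 2,2-dimethyl-2H-pyran fused to ring B, its oxygen ortho to the free B-ring hydroxyl | CC(C)=CCc1c2c(c3oc4oc5c6c(c(O)cc5c4c(=O)c3c1O)OC(C)(C)C=C6)C=CC(C)(C)O2 | target

**Step count and risks**
Total steps: 11 (steps 1–4 ring-B branch, steps 5–10 ring-A branch, step 11 union). Longest linear sequence: 7 steps (steps 5–11).

Steps most likely to fail:

1. Step 11. The conjugate addition may go to the other free quinone carbon (C7) and give the isomeric furan fusion, the adduct hydroquinone may be oxidised by unreacted quinone, or the amine may be expelled too slowly from the hindered vinylogous urea. Fallback, from acetophenone 14 and quinone 10 to target 21: 14 is condensed with N,N-dimethylformamide dimethyl acetal to the open-chain enaminone F1. Classical Nenitzescu reaction of F1 with 10 in acetic acid gives the 3-aroyl-5-hydroxybenzofuran F2. DDQ in dioxane closes the γ-pyrone by dehydrogenative C–O bond formation between the chelated phenol and the furan C2, giving the O-allyl coumaronochromone F3. Claisen rearrangement (195 °C) then gives the 6-allyl-5-hydroxy coumaronochromone F4, and cross-metathesis with 2-methylbut-2-ene gives 21.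

2. Step 2. Retro-aldol cleavage of the lithium aldolate may outrun ring closure, proton transfer to acetone may lead to self-condensation, or the aldolate may dehydrate to the enone. Fallback, from 3 back to 7: the fluoride is displaced with the alkoxide of 2-(methylsulfonyl)ethanol (NaH, DMF), which eliminates in situ to the phenol 1-(2-hydroxy-3,6-dimethoxyphenyl)ethan-1-one F5. Kabbe condensation of F5 with acetone and pyrrolidine then gives 7, the acetone-derived bonds now being C3–C2 and O–C2.

3. Step 6. Alkylation may occur at the other hydroxyl or at both, which would invert the later pyrone regiochemistry from angular to linear. Fallback, from 12 (isolated by ending step 5 after the 65 °C stage) back to 14: mono-allylation of one of the two equivalent ortho hydroxyls of 12 (allyl bromide, K2CO3, acetone) gives the allyl propargyl diether F6. Heating F6 at 130 °C then directs the propargyl Claisen cyclisation to the carbon next to the remaining chelated hydroxyl (bond fixation), giving 14.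

Further compounds
F1 | step 11 | (E)-3-(dimethylamino)-1-[5-hydroxy-2,2-dimethyl-7-(prop-2-en-1-yloxy)-2H-chromen-6-yl]prop-2-en-1-one | CN(C)/C=C/C(=O)c1c(OCC=C)cc2OC(C)(C)C=Cc2c1O
F2 | step 11 | [5-hydroxy-2,2-dimethyl-7-(prop-2-en-1-yloxy)-2H-chromen-6-yl] ketone of the 3-position of the 5-hydroxybenzofuran carrying the fused 2,2-dimethylpyran (furo[2,3-f]chromene core) | O=C(c1coc2c1cc(O)c1OC(C)(C)C=Cc12)c1c(OCC=C)cc2OC(C)(C)C=Cc2c1O
F3 | step 11 | 5-O-allyl-6-unsubstituted analogue of the target coumaronochromone | O=c1c2c3cc(O)c4OC(C)(C)C=Cc4c3oc2oc2c1c(OCC=C)cc1OC(C)(C)C=Cc21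
F4 | step 11 | 6-allyl (in place of 6-prenyl) analogue of the target coumaronochromone | O=c1c2c3cc(O)c4OC(C)(C)C=Cc4c3oc2oc2c1c(O)c(CC=C)c1OC(C)(C)C=Cc21
F5 | step 2 | 1-(2-hydroxy-3,6-dimethoxyphenyl)ethan-1-one | CC(=O)c1c(OC)ccc(OC)c1O
F6 | step 6 | 1-{2-hydroxy-4-[(2-methylbut-3-yn-2-yl)oxy]-6-(prop-2-en-1-yloxy)phenyl}ethan-1-one | CC(=O)c1c(O)cc(OC(C)(C)C#C)cc1OCC=C
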